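The runs are simulated with made-up constants; scatter was added.

A ratio opens the reckoning: the logarithm of charged over remaining substrate at 15.0 min is 0.755 in the south run and 1.56 in the north-west run, a factor of 2.07, close to the factor 2.21 between their catalyst charges, since both carry the same mol%.

| flask | substrate | reagent | free catalyst | remark |
|---|---|---|---|---|
| south | 29 mM | 0.95 equiv | 0.081 mol% | run made earlier |
| north-west | 64 mM | 0.95 equiv | 0.081 mol% | run made earlier |
| north | 43 mM | 0.47 equiv | 0.081 mol% | run made earlier |
| flask | 43 mM | 0.950 equiv | 0.081 mol% |  |

| run | time / min | product / % | substrate / % |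
|---|---|---|---|
| south | 1.33 | 1 | 87 |
| south | 2.00 | 3 | 84 |
| south | 3.00 | 2 | 74 |
| south | 5.00 | 10 | 66 |
| south | 10.0 | 14 | 52 |
| south | 15.0 | 14 | 47 |
| north-west | 1.33 | 7 | 74 |
| north-west | 2.00 | 17 | 67 |
| north-west | 3.00 | 24 | 52 |
| north-west | 5.00 | 36 | 37 |
| north-west | 10.0 | 50 | 23 |
| north-west | 15.0 | 57 | 21 |
| north | 1.33 | 0 | 80 |
| north | 2.50 | 3 | 66 |
| north | 4.00 | 8 | 61 |
| north | 8.00 | 17 | 43 |
| north | 15.0 | 21 | 29 |

(standard deviation of a reading: 1.5 percentage points)



- factor on the rate of making product when 50% of the substrate are converted if free catalyst is charged twice over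
- factor on the rate when 50% of the substrate are converted if free catalyst is charged at 0.8 mol% instead

The reckoning here takes substrate loss as proportional to substrate and free catalyst, and catalyst loss as proportional to free catalyst. That logarithm then grows in step with the share of catalyst lost. Its limit scales with the charge, so the south reading, taken as that limit and scaled to the flask, gives 1.12. At 50% conversion the logarithm is ln 2, so the surviving share is one minus ln 2 over that limit. Doubling the charge doubles the limit and raises this share. Taking product rate as proportional to free catalyst at equal composition, the factor is 3.63.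

The weak link is that the last reading of the south run, at 15.0 min, need not be that limit: the logarithm of that run gained 0.238 from 5.00 min to 10.0 min, then 0.101 by 15.0 min. A geometric tail adds 0.0744, so the flask's reach, the limiting logarithm of charged over remaining substrate, reads 1.23. The factors become 3.29 and 21.3.

The forecast gives lower values than this reckoning, 1.9 and 7: “I lean towards near first order, with some saturation at tenfold.”

The flask gives 3.18 and 20.4, above the forecast.

    reagent + free catalyst + intermediate → free catalyst + product (k = 3270 L² mol⁻² s⁻¹)
    substrate + free catalyst → free catalyst + intermediate (k = 86.7 L mol⁻¹ s⁻¹)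
    free catalyst → spent catalyst (k = 0.00236 s⁻¹)

Each free catalyst passes substrate at 220 min⁻¹, with substrate as charged, and turns into spent catalyst at 0.14 min⁻¹, a ratio of 1571, which multiplied by the loading 0.081 mol% gives 1.28, corresponding to 27.8% substrate remaining, and the flask holds 27.8% at 250 min. With the reach read from the runs, scaled to 0.8 mol% as 12.1, the reckoned share of free catalyst at 50% conversion is 94.3% of its charge, against 43.6% at 0.081 mol%.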